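**Plan**
- Retrosynthesis: cut the C6 ester, then ring B at C5–C6 together with one C4–CH3 bond (aldehyde–alkene cyclization with methylative termination), then C7=C8 (aldol condensation), C8–C9 (enolate alkylation) and C10–CH3 (conjugate addition).
- Forward: ring A is made first as a cyclohexene carrying the C10 quaternary carbon and a C4=C5 double bond; the chain C9–C8(C12)=C7–C6HO is grown from the acetate arm on C10; ring B closes last by C5–C6.
- Enabling feature: C4, the gem-dimethyl carbon of ring A, is bonded to C5 and stands 1,3 to the C6 oxygen. A C4=C5 alkene can therefore attack a C6 aldehyde with C4 as tertiary cationic terminus, and the cation takes up the second methyl group.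
- Stereochemistry: C10 from ligand-controlled copper-catalysed methyl addition; C5 by equilibration of the 7-en-6-one to the trans-fused decalin; C6 (hydride) and C9 (enolate hydroxylation) by attack on the α-face, away from the axial C4 and C10 methyl groups; the trienoate geometry from (2E,4E)-hexa-2,4-dienal.

Key step: step 7

Assumption: the target is taken as the open 12-aldehyde 11-carboxylic acid drawn; its possible ring–chain tautomerism to the 12-hydroxy-11,12-lactone is not treated separately. Drimane numbering is used throughout (ring A: C1–C5 and C10; ring B: C5–C10; C11 on C9, C12 on C8).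

**Route**

Step 1
Reactants: 1 3-ethoxycyclohex-2-en-1-one; 2 tert-butyl acetate
Product: 4 tert-butyl 2-(3-oxocyclohex-1-en-1-yl)acetate, via hydroxy enol ether 3 (not isolated)
Conditions: LiN(iPr)2, THF, −78 °C, then 1; 1 M aq. HCl, 0 °C to rt
Reagents that add atoms: water, O
Why: Stork–Danheiser sequence: the lithium enolate of 2 adds 1,2 to the vinylogous ester and acid hydrolysis of the enol ether with loss of the tertiary hydroxyl transposes the enone, so the acetate arm (future C9 and C11) ends up on the β-carbon (future C10); no stereocentre is formed.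

Step 2
Reactants: 4
Product: 6 tert-butyl 2-[(1R)-1-methyl-3-(trifluoromethylsulfonyloxy)cyclohex-2-en-1-yl]acetate, via aluminium enolate 5 (not isolated)
Conditions: Me3Al (1.5 equiv), Cu(O2CC4H3S) (5 mol %), phosphoramidite L* (10 mol %; O,O′-(S)-1,1′-binaphthalene-2,2′-diyl N,N-bis[(S)-1-phenylethyl]phosphoramidite or its enantiomer, whichever delivers the R product), Et2O, −30 °C; MeLi, THF, −78 °C; PhNTf2, −78 °C to rt
Reagents that add atoms: trimethylaluminium, C[Al](C)C; N-phenylbis(trifluoromethanesulfonimide), O=S(=O)(N(c1ccccc1)S(=O)(=O)C(F)(F)F)C(F)(F)F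
Why: Copper-catalysed asymmetric conjugate addition of Me3Al to the β,β-disubstituted enone: the chiral phosphoramidite–methylcopper complex selects one enone face and so sets the quaternary carbon (future C10), and O-triflation of the regiodefined enolate (activated as its lithium aluminate) fixes the double bond between future C4 and C5.

Step 3
Reactants: 6
Product: 7 tert-butyl 2-[(1R)-1,3-dimethylcyclohex-2-en-1-yl]acetate
Conditions: MeZnCl (2 equiv), Pd(PPh3)4 (5 mol %), THF, 50 °C
Reagents that add atoms: methylzinc chloride, C[Zn]Cl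
Why: Negishi cross-coupling of the enol triflate with MeZnCl (oxidative addition to zerovalent palladium, transmetalation, reductive elimination) installs the C4 methyl group on the alkene without touching the ester or the quaternary centre.

Step 4
Reactants: 7; 8 2-bromo-N-methoxy-N-methylacetamide
Product: 9 tert-butyl 2-[(1S)-1,3-dimethylcyclohex-2-en-1-yl]-4-[methoxy(methyl)amino]-4-oxobutanoate (C9 epimers)
Conditions: LiN(iPr)2, THF/DMPU, −78 °C; then 8, −78 to −20 °C
Reagents that add atoms: none
Why: SN2 alkylation of the lithium ester enolate by the activated α-bromo amide forms C8–C9 and brings in C12 as a Weinreb amide; C9 forms as an epimer mixture that is of no consequence because C9 is re-set in step 10.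

Step 5
Reactants: 9; 10 2,2-dimethoxyacetaldehyde
Product: 13 tert-butyl (3E)-2-[(1S)-1,3-dimethylcyclohex-2-en-1-yl]-5,5-dimethoxy-3-[methoxy(methyl)carbamoyl]pent-3-enoate, via lithium aldolate 11 (not isolated), via mesylate 12 (not isolated)
Conditions: LiN(iPr)2, THF, −78 °C; 10 (anhydrous); MsCl, −78 to 0 °C; DBU (3 equiv), 40 °C
Reagents that add atoms: none
Why: Aldol addition of the kinetically formed amide enolate (the CH2 α to the amide is far more accessible than the neopentyl CH α to the tert-butyl ester) followed by mesylation and E1cB elimination gives the trisubstituted alkylidene, the E isomer (C6 trans to the amide carbonyl and cis to C9) being expected as the more stable arrangement.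

Step 6
Reactants: 13
Product: 14 tert-butyl (3E)-2-[(1S)-1,3-dimethylcyclohex-2-en-1-yl]-3-[methoxy(methyl)carbamoyl]-5-oxopent-3-enoate
Conditions: Amberlyst-15, acetone/H2O (20:1), rt
Reagents that add atoms: water, O
Why: Acid-catalysed acetal hydrolysis releases the C6 aldehyde, and because 4-oxo-2-enoic acid derivatives favour the geometry with the two carbonyl groups trans, any Z isomer from step 5 is expected to equilibrate to the required E enal under the acidic conditions.

Step 7
Reactants: 14
Product: 16 tert-butyl 6-hydroxy-12-[methoxy(methyl)amino]-12-oxo-5β-drim-7-en-11-oate (cis-fused; C6/C9 epimers), via chloro alkoxide 15 (not isolated)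
Conditions: Me2AlCl (3 equiv), CH2Cl2, −78 °C; then Me3Al (4 equiv), −78 to 0 °C; aq. KNaC4H4O6
Reagents that add atoms: trimethylaluminium, C[Al](C)C
Why: Proposed new method: Me2AlCl activates the aldehyde of 14 and C5 of the ring A alkene attacks C6 (cationic Prins addition), closing ring B in a 6-exo mode with the tertiary cation developing at C4 outside the new ring, the topology of the citronellal-to-isopulegol cyclization; with more than one equivalent of the chloroaluminium Lewis acid the zwitterion is expected to collapse by chloride delivery to C4 (chloro alkoxide 15) instead of by proton loss, and the tertiary C4–Cl bond is then re-ionized and methylated by Me3Al to complete the gem-dimethyl group. The closest known reaction types are the alkylaluminium-halide-induced cyclization of 6-alkenals to γ-chloro alcohols and the methylation of tertiary alkyl chlorides by Me3Al; their tandem use on a conjugated enal to build a decalin with its gem-dimethyl carbon is untested. Of the new stereocentres, C5 is set by the tether, which delivers C6 to the face of C5 on which C9 lies, so H5 ends up cis to the C10 methyl group (cis-fused, corrected in step 8); C6 forms as an epimer mixture that is erased in step 8; C4 is not stereogenic. The step needs ring closure to outrun methyl transfer to the aldehyde (secured by using Me2AlCl at −78 °C and adding Me3Al only afterwards) and substitution at C4 to outrun elimination (low temperature, non-basic medium).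

Step 8
Reactants: 16
Product: 18 tert-butyl 12-[methoxy(methyl)amino]-6,12-dioxodrim-7-en-11-oate (5α-H; trans-fused; C9 epimers), via cis-fused enone 17 (not isolated)
Conditions: Dess–Martin periodinane, CH2Cl2, rt; then DBU (0.5 equiv), toluene, 60 °C, argon
Reagents that add atoms: none
Why: Dess–Martin oxidation gives the 7-en-6-one, in which H5 is α to the ketone and should epimerize through the enol to the trans-fused isomer (5α-H, anti to the C10 methyl group), expected to be the more stable one as in natural 6-oxodrim-7-enes, which sets C5 and merges the C6 and C9 epimers.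

Step 9
Reactants: 18
Product: 19 tert-butyl 6β-hydroxy-12-[methoxy(methyl)amino]-12-oxodrim-7-en-11-oate (C9 epimers)
Conditions: NaBH4, CeCl3·7H2O, MeOH/THF, −40 °C
Reagents that add atoms: none
Why: Luche 1,2-reduction: hydride is expected to add to the α-face of C6 because the β-face is screened by the 1,3-diaxial methyl groups on C4 and C10, giving the axial 6β-alcohol.

Step 10
Reactants: 19
Product: 20 tert-butyl 6β,9α-dihydroxy-12-[methoxy(methyl)amino]-12-oxodrim-7-en-11-oate
Conditions: KN(SiMe3)2 (2.3 equiv), THF, −78 to −40 °C; 2-(phenylsulfonyl)-3-phenyloxaziridine, −78 °C; aq. NH4Cl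
Reagents that add atoms: 2-(phenylsulfonyl)-3-phenyloxaziridine, O=S(=O)(c1ccccc1)N1OC1c1ccccc1
Why: Oxaziridine α-hydroxylation of an ester enolate: the dianion (C6 alkoxide and C9 ester dienolate) should be oxidized at C9 on the α-face, anti to the axial C10 methyl group, which gives the 9α-hydroxy 9β-ester configuration and leaves the 7,8-double bond in place.

Step 11
Reactants: 20
Product: 21 tert-butyl 6β,9α-dihydroxy-12-oxodrim-7-en-11-oate
Conditions: iBu2AlH (4 equiv), THF, −78 °C; aq. KNaC4H4O6
Reagents that add atoms: none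
Why: Weinreb amide reduction: iBu2AlH adds once to give a chelated tetrahedral aluminium hemiaminal that collapses to the enal only on work-up, while the tert-butyl ester on the fully substituted C9 is too hindered to be reduced at −78 °C; no stereocentre is touched.

Step 12
Reactants: 22 (2E,4E)-hexa-2,4-dienal; 23 malonic acid
Product: 24 (2E,4E,6E)-octa-2,4,6-trienoic acid
Conditions: pyridine, piperidine (cat.), 90 °C
Reagents that add atoms: none
Why: Doebner–Knoevenagel condensation of the dienal with malonic acid followed by decarboxylation in pyridine gives the all-E trienoic acid, the new double bond forming with E geometry under thermodynamic control.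

Step 13
Reactants: 21; 24
Product: 26 tert-butyl 9α-hydroxy-6β-[(2E,4E,6E)-octa-2,4,6-trienoyloxy]-12-oxodrim-7-en-11-oate, via mixed anhydride 25 (not isolated)
Conditions: 24, 2,4,6-trichlorobenzoyl chloride, Et3N, toluene, rt; then 21, DMAP, rt
Reagents that add atoms: none
Why: Yamaguchi esterification: the mixed anhydride 25 acylates DMAP and the acylpyridinium is captured by the secondary 6β-hydroxyl, the tertiary 9α-hydroxyl being too hindered to compete; no stereocentre is touched.

Step 14
Reactants: 26
Product: 27 ustusoic acid B, (5S,6R,9S,10S)-9-hydroxy-6-[(2E,4E,6E)-octa-2,4,6-trienoyloxy]-12-oxodrim-7-en-11-oic acid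
Conditions: CF3CO2H/CH2Cl2 (1:4), 0 °C
Reagents that add atoms: none
Why: Acidolysis of the tert-butyl ester through the tert-butyl cation (lost as 2-methylpropene) frees the C11 acid under conditions that should leave the trienoate, the enal and the tertiary alcohol untouched; no stereocentre is affected.

**Compound list**

1 | 3-ethoxycyclohex-2-en-1-one | CCOC1=CC(=O)CCC1 | starting material
2 | tert-butyl acetate | CC(=O)OC(C)(C)C | starting material
3 | tert-butyl 2-(3-ethoxy-1-hydroxycyclohex-2-en-1-yl)acetate | CCOC1=CC(O)(CC(=O)OC(C)(C)C)CCC1 | intermediate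
4 | tert-butyl 2-(3-oxocyclohex-1-en-1-yl)acetate | O=C1C=C(CC(=O)OC(C)(C)C)CCC1 | intermediate
5 | dimethylaluminium enolate of tert-butyl 2-(1-methyl-3-oxocyclohexyl)acetate | CC(C)(C)OC(=O)C[C@@]1(C)CCCC(O[Al](C)C)=C1 | intermediate
6 | tert-butyl 2-[(1R)-1-methyl-3-(trifluoromethylsulfonyloxy)cyclohex-2-en-1-yl]acetate | CC(C)(C)OC(=O)C[C@@]1(C)CCCC(OS(=O)(=O)C(F)(F)F)=C1 | intermediate
7 | tert-butyl 2-[(1R)-1,3-dimethylcyclohex-2-en-1-yl]acetate | CC(C)(C)OC(=O)C[C@@]1(C)CCCC(C)=C1 | intermediate
8 | 2-bromo-N-methoxy-N-methylacetamide | CON(C)C(=O)CBr | starting material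
9 | tert-butyl 2-[(1S)-1,3-dimethylcyclohex-2-en-1-yl]-4-[methoxy(methyl)amino]-4-oxobutanoate (C9 epimers) | CON(C)C(=O)CC(C(=O)OC(C)(C)C)[C@@]1(C)CCCC(C)=C1 | intermediate
10 | 2,2-dimethoxyacetaldehyde | COC(OC)C=O | starting material
11 | lithium aldolate of 9 with 10 (diastereomer mixture) | COC(OC)C(O[Li])C(C(=O)N(C)OC)C(C(=O)OC(C)(C)C)[C@@]1(C)CCCC(C)=C1 | intermediate
12 | mesylate of the aldol (diastereomer mixture) | COC(OC)C(OS(C)(=O)=O)C(C(=O)N(C)OC)C(C(=O)OC(C)(C)C)[C@@]1(C)CCCC(C)=C1 | intermediate
13 | tert-butyl (3E)-2-[(1S)-1,3-dimethylcyclohex-2-en-1-yl]-5,5-dimethoxy-3-[methoxy(methyl)carbamoyl]pent-3-enoate (C9 epimers) | COC(OC)/C=C(\C(C(=O)OC(C)(C)C)[C@@]1(C)CCCC(C)=C1)C(=O)N(C)OC | intermediate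
14 | tert-butyl (3E)-2-[(1S)-1,3-dimethylcyclohex-2-en-1-yl]-3-[methoxy(methyl)carbamoyl]-5-oxopent-3-enoate (C9 epimers) | O=C/C=C(\C(C(=O)OC(C)(C)C)[C@@]1(C)CCCC(C)=C1)C(=O)N(C)OC | intermediate
15 | dimethylaluminium alkoxide of the cis-fused C4 chloride (4-chloro-4-methyl, 5β-H, 10β-methyl; C4/C6/C9 epimers) | C[Al](C)OC1C=C(C(=O)N(C)OC)C(C(=O)OC(C)(C)C)[C@@]2(C)CCCC(C)(Cl)[C@@H]12 | intermediate
16 | tert-butyl 6-hydroxy-12-[methoxy(methyl)amino]-12-oxo-5β-drim-7-en-11-oate (cis-fused, 10β-methyl; C6/C9 epimers) | OC1C=C(C(=O)N(C)OC)C(C(=O)OC(C)(C)C)[C@@]2(C)CCCC(C)(C)[C@@H]12 | intermediate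
17 | tert-butyl 12-[methoxy(methyl)amino]-6,12-dioxo-5β-drim-7-en-11-oate (cis-fused; C9 epimers) | O=C1C=C(C(=O)N(C)OC)C(C(=O)OC(C)(C)C)[C@@]2(C)CCCC(C)(C)[C@@H]12 | intermediate
18 | tert-butyl 12-[methoxy(methyl)amino]-6,12-dioxodrim-7-en-11-oate (5α-H, trans-fused; C9 epimers) | O=C1C=C(C(=O)N(C)OC)C(C(=O)OC(C)(C)C)[C@@]2(C)CCCC(C)(C)[C@H]12 | intermediate
19 | tert-butyl 6β-hydroxy-12-[methoxy(methyl)amino]-12-oxodrim-7-en-11-oate (C9 epimers) | O[C@@H]1C=C(C(=O)N(C)OC)C(C(=O)OC(C)(C)C)[C@@]2(C)CCCC(C)(C)[C@H]12 | intermediate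
20 | tert-butyl 6β,9α-dihydroxy-12-[methoxy(methyl)amino]-12-oxodrim-7-en-11-oate | O[C@@H]1C=C(C(=O)N(C)OC)[C@](O)(C(=O)OC(C)(C)C)[C@@]2(C)CCCC(C)(C)[C@H]12 | intermediate
21 | tert-butyl 6β,9α-dihydroxy-12-oxodrim-7-en-11-oate | O[C@@H]1C=C(C=O)[C@](O)(C(=O)OC(C)(C)C)[C@@]2(C)CCCC(C)(C)[C@H]12 | intermediate
22 | (2E,4E)-hexa-2,4-dienal | C/C=C/C=C/C=O | starting material
23 | malonic acid | OC(=O)CC(=O)O | starting material
24 | (2E,4E,6E)-octa-2,4,6-trienoic acid | C/C=C/C=C/C=C/C(=O)O | intermediate
25 | (2E,4E,6E)-octa-2,4,6-trienoic 2,4,6-trichlorobenzoic anhydride | C/C=C/C=C/C=C/C(=O)OC(=O)c1c(Cl)cc(Cl)cc1Cl | intermediate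
26 | tert-butyl 9α-hydroxy-6β-[(2E,4E,6E)-octa-2,4,6-trienoyloxy]-12-oxodrim-7-en-11-oate | C/C=C/C=C/C=C/C(=O)O[C@@H]1C=C(C=O)[C@](O)(C(=O)OC(C)(C)C)[C@@]2(C)CCCC(C)(C)[C@H]12 | intermediate
27 | ustusoic acid B | C/C=C/C=C/C=C/C(=O)O[C@@H]1C=C(C=O)[C@](O)(C(=O)O)[C@@]2(C)CCCC(C)(C)[C@H]12 | target

**Step count and risks**

Total step count: 14. Longest linear sequence: 13 steps (steps 1–11, 13 and 14; step 12 is a one-step branch).

Steps most likely to fail:

1. Step 7 (labelled). What may go wrong: methyl transfer from aluminium to the aldehyde before ring closure, loss of a proton from the C4 cation in place of chloride capture, or elimination in place of substitution during the methylation. The fallback uses known chemistry, sets out from 14 and comes back at 16. Compound 14 is cyclized with Me2AlCl (1.1 equiv, CH2Cl2, −78 °C) under intramolecular carbonyl-ene conditions to the homoallylic alcohol with an exocyclic methylene group on C4, the ene product F1 (its endocyclic C3=C4 isomer would behave alike). Markovnikov addition of anhydrous HCl (CH2Cl2, −40 °C) gives the tertiary chloride, the chloro alcohol F2. Methylation of the tertiary chloride with Me3Al (CH2Cl2, −78 to 0 °C) then gives 16.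

2. Step 2. What may go wrong: deprotonation of the doubly activated CH2 of 4 by Me3Al in place of conjugate addition, or poor facial selectivity of the methyl transfer. The fallback sets out from 1 and comes back at 7, replacing asymmetric catalysis by a sigmatropic rearrangement and a resolution. MeLi adds to 1 to give the methyl adduct F3 (not isolated), and dilute acid transposes it to 3-methylcyclohex-2-en-1-one F4. A second MeLi addition gives racemic 1,3-dimethylcyclohex-2-en-1-ol F5. Johnson–Claisen rearrangement (MeC(OEt)3, EtCO2H cat., 140 °C) forms the quaternary carbon and the C4=C5 alkene in racemic ethyl 2-(1,3-dimethylcyclohex-2-en-1-yl)acetate F6. Saponification (LiOH, aq. THF) gives the racemic acid F7, which is resolved by crystallization with an enantiopure 1-phenylethylamine to (R)-2-(1,3-dimethylcyclohex-2-en-1-yl)acetic acid F8. tert-Butyl 2,2,2-trichloroacetimidate with catalytic BF3·OEt2 converts F8 into 7.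

3. Step 8. What may go wrong: slow or incomplete epimerization at C5 because the base mainly forms the extended C9 enolate, an equilibrium that does not lie far enough on the trans side, or migration of the double bond to C8=C9. The fallback sets out from 16 and comes back at 18, setting C5 under kinetic control. Compound 16 is converted into the mesylate F9 (MsCl, Et3N, CH2Cl2) and eliminated with DBU to the 5,7-diene F10. Hydroboration–oxidation (BH3·THF, 0 °C; NaBO3) of the electron-rich C5=C6 bond from the α-face, anti to the C4 and C10 methyl groups, adds H to C5 and OH to C6 in a syn fashion and should give the trans-fused 6α-alcohol F11. Dess–Martin oxidation of F11 gives 18.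

Further compounds
F1 | step 7 | tert-butyl 6-hydroxy-4-methylidene-12-[methoxy(methyl)amino]-12-oxo-18-nor-5β-drim-7-en-11-oate (cis-fused; C6/C9 epimers) | OC1C=C(C(=O)N(C)OC)C(C(=O)OC(C)(C)C)[C@@]2(C)CCCC(=C)[C@@H]12
F2 | step 7 | tert-butyl 4-chloro-6-hydroxy-12-[methoxy(methyl)amino]-12-oxo-18-nor-5β-drim-7-en-11-oate (cis-fused; C4/C6/C9 epimers) | OC1C=C(C(=O)N(C)OC)C(C(=O)OC(C)(C)C)[C@@]2(C)CCCC(C)(Cl)[C@@H]12
F3 | step 2 | 3-ethoxy-1-methylcyclohex-2-en-1-ol (racemic) | CCOC1=CC(C)(O)CCC1
F4 | step 2 | 3-methylcyclohex-2-en-1-one | CC1=CC(=O)CCC1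
F5 | step 2 | 1,3-dimethylcyclohex-2-en-1-ol (racemic) | CC1=CC(C)(O)CCC1
F6 | step 2 | ethyl 2-(1,3-dimethylcyclohex-2-en-1-yl)acetate (racemic) | CCOC(=O)CC1(C)CCCC(C)=C1
F7 | step 2 | 2-(1,3-dimethylcyclohex-2-en-1-yl)acetic acid (racemic) | OC(=O)CC1(C)CCCC(C)=C1
F8 | step 2 | (R)-2-(1,3-dimethylcyclohex-2-en-1-yl)acetic acid | OC(=O)C[C@@]1(C)CCCC(C)=C1
F9 | step 8 | tert-butyl 6-(methylsulfonyloxy)-12-[methoxy(methyl)amino]-12-oxo-5β-drim-7-en-11-oate (cis-fused; C6/C9 epimers) | CS(=O)(=O)OC1C=C(C(=O)N(C)OC)C(C(=O)OC(C)(C)C)[C@@]2(C)CCCC(C)(C)[C@@H]12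
F10 | step 8 | tert-butyl 12-[methoxy(methyl)amino]-12-oxodrima-5,7-dien-11-oate (C9 epimers) | CON(C)C(=O)C1=CC=C2C(C)(C)CCC[C@]2(C)C1C(=O)OC(C)(C)C
F11 | step 8 | tert-butyl 6α-hydroxy-12-[methoxy(methyl)amino]-12-oxodrim-7-en-11-oate (5α-H, trans-fused; C9 epimers) | O[C@H]1C=C(C(=O)N(C)OC)C(C(=O)OC(C)(C)C)[C@@]2(C)CCCC(C)(C)[C@H]12
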